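## The problem

The target 11 is a 2,3-dihydrobenzofuran. Its benzo ring (ring A, C3a–C7a) is fused to a dihydrofuran made of O1, C2 and C3. C2 carries ring B (3,4-dimethoxyphenyl), C3 a hydroxymethyl group, C7 a free phenol and C5 an (E)-acrylic acid. Ring A is therefore 1,2,3,5-tetrasubstituted with two neighbouring oxygens that must be told apart: O1 closes the heterocycle, O7 must end as a free hydroxyl. The two contiguous stereocentres are 2R and 3S, with aryl and hydroxymethyl trans. They are not of equal standing. While C3 carries a carbonyl group it can be epimerised and takes the more stable trans arrangement dictated by C2. C2 is an ether carbon without an acidic hydrogen, so it must be created in its absolute sense and cannot be repaired later. Three groups limit the conditions: the C2–O1 benzylic ether, which the para-methoxy group of ring B helps to ionise in strong acid; the catechol monoether of ring A, which is easily oxidised once O7 is free; and the acrylic acid, which would not survive hydride reduction of a neighbouring ester and so should arrive late. The enabling feature is that the O1–C2 bond and the bond from C3 to the hydroxymethyl carbon are vicinal across C2–C3, with O1 already on ring A ortho to C3a. The heterocycle is thus the formal adduct of a phenol oxygen and a one-carbon unit across the C2=C3 double bond of a 2-hydroxystilbene.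

## Retrosynthesis

**Periphery.** Removing the methoxymethyl (MOM) group from O7 leads from 11 back to acid 10. Cutting the C5–vinyl bond of 10 gives aryl bromide 8 and acrylic acid 9. This is preferred to cutting the side-chain C=C bond (aldehyde plus malonic acid), because a formyl group at C5 would need an acetal through the carbonylation in methanol and the hydride step. A bromide is inert to divalent palladium, methoxide and borohydride and needs no protection. The forward Mizoroki–Heck reaction must tolerate a free primary alcohol, and the final acetal hydrolysis must leave the C2–O1 bond alone.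

**Oxidation state and C3.** Alcohol 8 is the reduction product of trans ester 7, which is the C3 epimer of cis ester 6. No skeletal bond is cut here. An ester at C3 is the direct outcome of a carbonylation and also the handle that lets C2 dictate C3 under equilibrating conditions. The stereochemical problem shrinks to one centre, C2.

**Key disconnection.** Ester 6 is cut at O1–C2 and at the bond between C3 and the ester carbon, giving stilbene phenol 5, carbon monoxide and methanol. Cutting C2–C3 instead (aldol or carbene-insertion logic) leaves an arylacetic acid that takes several steps to make. Cutting C3–C3a calls for an aryl shift or an arylation at a hindered carbon. The chosen cut removes the ring and both stereocentres at once and leaves a flat, achiral precursor with every carbon but one in place. It asks for oxypalladation of an (E)-1,2-diarylethene by the ortho-phenol with control of the alkene face, and capture of the benzylic palladium intermediate by CO before β-hydride elimination can aromatise the ring.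

**Stilbene.** Stilbene 5 is cut at its double bond into salicylaldehyde 2 and phosphonate 4 (Horner–Wadsworth–Emmons). A Mizoroki–Heck union of an ortho-bromophenol derivative with a styrene would cut C3–C3a instead. That route needs O1 masked during coupling and freed afterwards. The usual temporary group, an allyl ether, would sit ortho to the bromide, where intramolecular carbopalladation and allyl transfer to zerovalent palladium compete. The olefination gives the free phenol directly, with the (E) geometry on which the key step depends. It must cope with an aldehyde deactivated as its phenoxide.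

**Building blocks.** Aldehyde 2 comes from commercial 5-bromo-2,3-dihydroxybenzaldehyde 1 by protecting only the C3 hydroxyl (future O7). Phosphonate 4 comes from 3,4-dimethoxybenzyl chloride 3 by a Michaelis–Arbuzov reaction. In 1 the bromine is already para to the future O1 (the future C5) and the formyl carbon becomes C3, so all ring A substituents are bought. The protection must discriminate between two phenols and relies on their different nucleophilicity in the dianion.

## Roads not taken

**Alternative 1:** Ring A itself is cut at C3a–C7a and C6–C7. It would be assembled from a 2,4-disubstituted furan attached to C3 and an ethynyl ether on the C2 oxygen.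
- Forward step: Ph3PAuNTf2 (monovalent gold) activates the alkyne, the furan attacks the oxygen-bearing alkyne carbon (closing the dihydrofuran), and furan opening and reclosure build ring A with the furan oxygen delivered to C7. The product is (2R,3S)-3,5-bis{[(tert-butyldimethylsilyl)oxy]methyl}-2-(3,4-dimethoxyphenyl)-2,3-dihydro-1-benzofuran-7-ol A1.
- Merits: the substitution pattern of ring A is fixed by construction. O7 arrives free and distinct from O1 without protecting-group logic. C2 and C3 are set beforehand by open-chain methods and are not touched by the metal step.
- Weak points: the substrate is an ethynyl ether of a secondary benzylic alcohol that ionises easily, so it is hard to make and handle. Oxygen-substituted alkynes are not established partners in the furan–alkyne phenol synthesis. The open-chain precursor with its stereodiad, furan and two masked hydroxymethyl groups needs many steps. A1 still requires differentiation of two primary silyl ethers, a selective benzylic oxidation and chain extension.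
- Comparison: this road is better in that its stereochemistry does not rest on an untested asymmetric catalytic event and O7 needs no protection. The chosen plan sets against it a two-step access to the cyclisation substrate, catalytic generation of chirality and a C5 handle that becomes the acrylic acid in one step.

**Alternative 2:** The cut is at C2–C3 and O1–C2. C2 with ring B would come as a benzylic sulfonium ylide of a chiral sulfide, and ring A with C3 as an ortho-quinone methide released from a sulfone by base.
- Forward step: with Cs2CO3 the ylide carbon adds to the methide carbon and the phenoxide displaces the sulfide. This gives the trans product tert-butyl{[(2R,3S)-5-bromo-2-(3,4-dimethoxyphenyl)-7-(methoxymethoxy)-2,3-dihydro-1-benzofuran-3-yl]methoxy}dimethylsilane A2.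
- Merits: the trans relationship arises directly and C3 is already at the alcohol oxidation state. That saves the epimerisation and the reduction, two steps after the key step. A2 has the same bromide and MOM group as compound 8, so the endgame would be shared.
- Weak points: a quinone methide carrying a silyloxymethyl group on the methide carbon can tautomerise to a hydroxystyrene or lose silanolate. Semi-stabilised ylides of electron-rich benzyl sulfonium salts are prone to rearrangement and give weaker stereocontrol. Both stereocentres depend on a stoichiometric chiral sulfonium salt. The sulfone precursor takes several steps.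
- Comparison: this road is shorter after the ring closure and needs no C3 correction. The chosen plan sets against it catalytic rather than stoichiometric chirality, a simpler substrate, and a C3 configuration fixed by equilibration, independent of the diastereoselectivity of the ring-forming step.

**Alternative 3:** The cut is at C3–C3a, formed by migration of the ring A carbon of an enantioenriched flavanone from the carbonyl carbon to its neighbour.
- Forward step: PhI(OAc)2 with H2SO4 in HC(OMe)3 passes through the enol ether and a trivalent-iodine adduct and contracts the pyranone to methyl (2R,3R)-5-bromo-2-(3,4-dimethoxyphenyl)-7-(pivaloyloxy)-2,3-dihydro-1-benzofuran-3-carboxylate A3.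
- Merits: the ring contraction belongs to a documented reaction class and gives the trans ester directly. A3 differs from compound 7 only in the O7 protecting group, so the endgame would be the same.
- Weak points: C2 must be set in the flavanone, whose C2–O1 bond opens reversibly to the hydroxychalcone in acid or base, and the contraction runs in sulfuric acid. With an electron-rich ring B, migration of ring B (isoflavone formation) and dehydrogenation to the flavone are the typical diversions. Chalcone formation and an asymmetric ring closure add steps before the key step.
- Comparison: this road carries less method risk in its key step than the chosen plan. The chosen plan sets against it that C2 is created in the ring-forming step and never sits beside a ketone where it can racemise, and that no competing aryl migration exists.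

Key step: step 4

Assumption: the enantiomer of Bn-BOXAX is chosen so that its palladium complex delivers O1 to the alkene face that gives 2R. The sense of induction of a 5-endo oxypalladation cannot be read from the known exo cyclisations.

## Route

Step 1
Reactants: 1 5-bromo-2,3-dihydroxybenzaldehyde
Product: 2 5-bromo-2-hydroxy-3-(methoxymethoxy)benzaldehyde
Conditions: NaH (2.2 equiv), THF–DMSO, 0 °C; MOMCl (1.0 equiv), 0 °C → rt
Reagents that add atoms: chloromethyl methyl ether, COCCl
Why: Williamson-type O-alkylation of the dianion; the C3 phenoxide, neither conjugated with nor chelated to the formyl group, is the more nucleophilic oxygen and should take the single equivalent of MOMCl, leaving the C2 hydroxyl (future O1) free.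

Step 2
Reactants: 3 3,4-dimethoxybenzyl chloride
Product: 4 diethyl [(3,4-dimethoxyphenyl)methyl]phosphonate
Conditions: P(OEt)3 (neat), 130 °C
Reagents that add atoms: triethyl phosphite, CCOP(OCC)OCC
Why: Michaelis–Arbuzov reaction of a reactive benzylic chloride; chloroethane distils off and drives the reaction.

Step 3
Reactants: 2 5-bromo-2-hydroxy-3-(methoxymethoxy)benzaldehyde; 4 diethyl [(3,4-dimethoxyphenyl)methyl]phosphonate
Product: 5 4-bromo-2-[(E)-2-(3,4-dimethoxyphenyl)ethenyl]-6-(methoxymethoxy)phenol
Conditions: t-BuOK (3 equiv), DMF, 0 °C → rt
Reagents that add atoms: none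
Why: Horner–Wadsworth–Emmons olefination; excess base covers the phenol and forms the phosphonate anion, and reversible addition of this semi-stabilised anion followed by syn-elimination of phosphate should favour the (E)-stilbene; the phenoxide lowers the electrophilicity of the aldehyde, hence the polar solvent.

Step 4
Reactants: 5 4-bromo-2-[(E)-2-(3,4-dimethoxyphenyl)ethenyl]-6-(methoxymethoxy)phenol
Product: 6 methyl (2R,3S)-5-bromo-2-(3,4-dimethoxyphenyl)-7-(methoxymethoxy)-2,3-dihydro-1-benzofuran-3-carboxylate (cis ester)
Conditions: Pd(OCOCF3)2 (10 mol %), Bn-BOXAX (20 mol %; the antipode that gives 2R), p-benzoquinone (4 equiv), CO (1 atm), MeOH–CH2Cl2, 0 °C → rt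
Reagents that add atoms: carbon monoxide, [C-]#[O+]; methanol, CO
Why: Proposed new method: the trifluoroacetate complex deprotonates the phenol to an aryloxide of divalent palladium, the (E)-alkene coordinates cis to it and inserts into the Pd–O bond (syn oxypalladation), forming O1–C2 and placing palladium on C3 as an eta-3 benzyl held by ring A; the closest known reaction type is the enantioselective Wacker-type cyclisation–methoxycarbonylation of alkenylphenols with Pd(OCOCF3)2, a binaphthyl bisoxazoline, p-benzoquinone and CO in methanol, so far run in the exo mode on non-conjugated alkenes, together with the oxidative palladium cyclisation of 2-hydroxystilbenes to 2-arylbenzofurans. The dihydrofuran closes in the 5-endo-trig mode, which is geometrically open because O1 and C3 can span palladium in a five-membered chelate before insertion. C2 is set by the ligand, 2,2'-bis(4-benzyl-4,5-dihydrooxazol-2-yl)-1,1'-binaphthyl (axis and oxazoline centres of like configuration), which selects the alkene face that binds palladium. C3 is set relative to C2 by the syn course of the insertion on the (E)-alkene and by CO insertion with retention, which together give the cis ester. After syn addition the only β-hydrogen, on C2, lies anti to palladium, so β-hydride elimination to the benzofuran is closed; the acyl complex formed with CO is cleaved by methanol and p-benzoquinone returns zerovalent palladium to the divalent state. The step needs syn over anti oxypalladation (chloride-free, ligand-bound catalyst under CO), attack of O1 at C2 (ring B makes C2 the cation-stabilising end and the only alternative is a four-membered ring) and face selection by the ligand. The MOM group keeps O7 from chelating or being oxidised, and the aryl bromide should not react with divalent palladium at room temperature.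

Step 5
Reactants: 6 methyl (2R,3S)-5-bromo-2-(3,4-dimethoxyphenyl)-7-(methoxymethoxy)-2,3-dihydro-1-benzofuran-3-carboxylate
Product: 7 methyl (2R,3R)-5-bromo-2-(3,4-dimethoxyphenyl)-7-(methoxymethoxy)-2,3-dihydro-1-benzofuran-3-carboxylate (trans ester)
Conditions: NaOMe (0.3 equiv), MeOH–THF, rt
Reagents that add atoms: none
Why: Base-mediated epimerisation alpha to the ester; the C3 enolate is reprotonated, so the cis ester should equilibrate to the less strained trans ester, while C2 has no acidic hydrogen and is untouched; methoxide matches the ester, so transesterification is degenerate.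

Step 6
Reactants: 7 methyl (2R,3R)-5-bromo-2-(3,4-dimethoxyphenyl)-7-(methoxymethoxy)-2,3-dihydro-1-benzofuran-3-carboxylate
Product: 8 [(2R,3S)-5-bromo-2-(3,4-dimethoxyphenyl)-7-(methoxymethoxy)-2,3-dihydro-1-benzofuran-3-yl]methanol
Conditions: LiBH4, THF, 0 °C → rt
Reagents that add atoms: none
Why: Chemoselective ester reduction with LiBH4; aryl bromide, MOM acetal and benzylic ether are inert to borohydride, and C3 is no longer epimerisable once reduced (the descriptor changes from 3R to 3S only through the priority change).

Step 7
Reactants: 8 [(2R,3S)-5-bromo-2-(3,4-dimethoxyphenyl)-7-(methoxymethoxy)-2,3-dihydro-1-benzofuran-3-yl]methanol; 9 acrylic acid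
Product: 10 (2E)-3-[(2R,3S)-2-(3,4-dimethoxyphenyl)-3-(hydroxymethyl)-7-(methoxymethoxy)-2,3-dihydro-1-benzofuran-5-yl]prop-2-enoic acid
Conditions: Pd(OAc)2 (5 mol %), P(o-tol)3 (15 mol %), Et3N, DMF, 100 °C
Reagents that add atoms: none
Why: Mizoroki–Heck reaction of an aryl bromide with acrylic acid (present as its triethylammonium salt); syn-carbopalladation and syn-β-hydride elimination should give the (E)-cinnamic acid, and the primary alcohol, MOM ether and both stereocentres are indifferent to amine base.

Step 8
Reactants: 10 (2E)-3-[(2R,3S)-2-(3,4-dimethoxyphenyl)-3-(hydroxymethyl)-7-(methoxymethoxy)-2,3-dihydro-1-benzofuran-5-yl]prop-2-enoic acid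
Product: 11 (2E)-3-[(2R,3S)-2-(3,4-dimethoxyphenyl)-7-hydroxy-3-(hydroxymethyl)-2,3-dihydro-1-benzofuran-5-yl]prop-2-enoic acid
Conditions: 3 M HCl (aq), THF, 40 °C
Reagents that add atoms: none
Why: Acid hydrolysis of the aryl MOM acetal through its oxocarbenium ion; dilute aqueous acid without alcohol solvent avoids esterification of the acid, and ring B has no free para-hydroxyl, so the C2–O1 ether should not open through a quinone methide under these mild conditions.

## Compound list

1 | 5-bromo-2,3-dihydroxybenzaldehyde | O=Cc1cc(Br)cc(O)c1O | starting material
2 | 5-bromo-2-hydroxy-3-(methoxymethoxy)benzaldehyde | COCOc1cc(Br)cc(C=O)c1O | intermediate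
3 | 3,4-dimethoxybenzyl chloride (4-(chloromethyl)-1,2-dimethoxybenzene) | COc1ccc(CCl)cc1OC | starting material
4 | diethyl [(3,4-dimethoxyphenyl)methyl]phosphonate | CCOP(=O)(Cc1ccc(OC)c(OC)c1)OCC | intermediate
5 | 4-bromo-2-[(E)-2-(3,4-dimethoxyphenyl)ethenyl]-6-(methoxymethoxy)phenol | COCOc1cc(Br)cc(/C=C/c2ccc(OC)c(OC)c2)c1O | intermediate
6 | methyl (2R,3S)-5-bromo-2-(3,4-dimethoxyphenyl)-7-(methoxymethoxy)-2,3-dihydro-1-benzofuran-3-carboxylate (cis) | COc1ccc([C@@H]2Oc3c(OCOC)cc(Br)cc3[C@@H]2C(=O)OC)cc1OC | intermediate
7 | methyl (2R,3R)-5-bromo-2-(3,4-dimethoxyphenyl)-7-(methoxymethoxy)-2,3-dihydro-1-benzofuran-3-carboxylate (trans) | COc1ccc([C@@H]2Oc3c(OCOC)cc(Br)cc3[C@H]2C(=O)OC)cc1OC | intermediate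
8 | [(2R,3S)-5-bromo-2-(3,4-dimethoxyphenyl)-7-(methoxymethoxy)-2,3-dihydro-1-benzofuran-3-yl]methanol | COc1ccc([C@@H]2Oc3c(OCOC)cc(Br)cc3[C@H]2CO)cc1OC | intermediate
9 | acrylic acid (prop-2-enoic acid) | C=CC(=O)O | starting material
10 | (2E)-3-[(2R,3S)-2-(3,4-dimethoxyphenyl)-3-(hydroxymethyl)-7-(methoxymethoxy)-2,3-dihydro-1-benzofuran-5-yl]prop-2-enoic acid | COc1ccc([C@@H]2Oc3c(OCOC)cc(/C=C/C(=O)O)cc3[C@H]2CO)cc1OC | intermediate
11 | (2E)-3-[(2R,3S)-2-(3,4-dimethoxyphenyl)-7-hydroxy-3-(hydroxymethyl)-2,3-dihydro-1-benzofuran-5-yl]prop-2-enoic acid | COc1ccc([C@@H]2Oc3c(O)cc(/C=C/C(=O)O)cc3[C@H]2CO)cc1OC | target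

## Step count and risks

Total step count: 8. Longest linear sequence: 7 steps (steps 1, 3, 4, 5, 6, 7, 8, from 1 to 11).

**Step 4 (key step, new method).**
- What may go wrong: the 5-endo insertion of the stilbene into the Pd–O bond may be slower than external (anti) attack of the phenol on the coordinated alkene. The anti adduct has palladium syn to the C2 hydrogen and can aromatise by β-hydride elimination. If it is trapped by CO instead, it gives a trans ester of the opposite C2 series, so a mixed mechanism would erode enantiopurity after step 5. The cis ester 6 should therefore be separated from any trans ester before epimerisation. Face discrimination of a nearly symmetrical diarylethene may also be poor, and oxidative carbonylation of methanol or of the phenol may consume the oxidant.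
- Fallback (sets out from 2, returns at 6): known carbene chemistry that forms C2–C3 instead.
  - O-Alkylation of 2 with chloride 3 (K2CO3, DMF) would give 5-bromo-2-[(3,4-dimethoxyphenyl)methoxy]-3-(methoxymethoxy)benzaldehyde F1.
  - Addition of trichloromethanide (CCl3CO2Na, CCl3CO2H, DMF) would give 1-{5-bromo-2-[(3,4-dimethoxyphenyl)methoxy]-3-(methoxymethoxy)phenyl}-2,2,2-trichloroethanol F2.
  - Reductive Jocic-type homologation (NaBH4, NaOH, t-BuOH) would give {5-bromo-2-[(3,4-dimethoxyphenyl)methoxy]-3-(methoxymethoxy)phenyl}acetic acid F3.
  - Esterification (MeI, K2CO3, DMF) would give methyl {5-bromo-2-[(3,4-dimethoxyphenyl)methoxy]-3-(methoxymethoxy)phenyl}acetate F4.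
  - Diazo transfer (4-acetamidobenzenesulfonyl azide, DBU, MeCN) would give methyl diazo{5-bromo-2-[(3,4-dimethoxyphenyl)methoxy]-3-(methoxymethoxy)phenyl}acetate F5.
  - Enantioselective intramolecular insertion of the carbene into the benzylic ether C–H bond closes the ring to cis ester 6. The catalyst is a complex of divalent rhodium, Rh2(S-PTTL)4 (dirhodium tetrakis[N-phthaloyl-(S)-tert-leucinate]) or its enantiomer, in toluene at low temperature.

**Step 3.**
- What may go wrong: deprotonation of the phenol turns the aldehyde into a vinylogous carboxylate, so addition of the phosphonate anion may stall or stop at partial conversion.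
- Fallback (sets out from 2, returns at 5): run the olefination on a neutral aldehyde.
  - O-Allylation of 2 (allyl bromide, K2CO3, acetone) would give 5-bromo-3-(methoxymethoxy)-2-(prop-2-en-1-yloxy)benzaldehyde F6.
  - Horner–Wadsworth–Emmons reaction with 4 (NaH, THF) would give 5-bromo-1-[(E)-2-(3,4-dimethoxyphenyl)ethenyl]-3-(methoxymethoxy)-2-(prop-2-en-1-yloxy)benzene F7.
  - Allyl transfer to morpholine with Pd(PPh3)4 (zerovalent palladium) at room temperature frees O1 and gives 5. Here the bromide is para, not ortho, to the allyl ether, so no ring can close onto the allyl group.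

**Step 1.**
- What may go wrong: alkylation at the wrong oxygen, or double alkylation, if the two phenoxides of the dianion are not sufficiently different.
- Fallback (sets out from 1, returns at 2): exhaustive protection (MOMCl, i-Pr2NEt, CH2Cl2) would give 5-bromo-2,3-bis(methoxymethoxy)benzaldehyde F8. MgBr2·OEt2 in Et2O–CH2Cl2 chelates between the formyl oxygen and the ortho acetal and should remove only the C2 MOM group, giving 2.

**Step 5.**
- What may go wrong: the C3 enolate may expel the O1 phenoxide (retro-oxa-Michael ring opening). Reclosure would scramble C2. Equilibration may also stop short of completion.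
- Fallback (sets out from 6, returns at 8, bypassing 7): epimerise at the aldehyde stage, where a weak amine base suffices.
  - Half-reduction of 6 (i-Bu2AlH, CH2Cl2, −78 °C) would give (2R,3S)-5-bromo-2-(3,4-dimethoxyphenyl)-7-(methoxymethoxy)-2,3-dihydro-1-benzofuran-3-carbaldehyde F9.
  - Catalytic DBU (CH2Cl2, rt) would convert it into the trans isomer (2R,3R)-5-bromo-2-(3,4-dimethoxyphenyl)-7-(methoxymethoxy)-2,3-dihydro-1-benzofuran-3-carbaldehyde F10.
  - NaBH4 (MeOH, 0 °C) then gives 8.

**Step 7.**
- What may go wrong: slow oxidative addition into the electron-rich aryl bromide at a temperature where acrylic acid polymerises, or loss of bromine by hydride transfer from the alkoxide.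
- Fallback (sets out from 8, returns at 10): treatment of 8 with n-BuLi (2.2 equiv, THF, −78 °C; alkoxide formation, then bromine–lithium exchange) and DMF would give (2R,3S)-2-(3,4-dimethoxyphenyl)-3-(hydroxymethyl)-7-(methoxymethoxy)-2,3-dihydro-1-benzofuran-5-carbaldehyde F11. Knoevenagel–Doebner condensation with malonic acid (pyridine, cat. piperidine, 90 °C) then gives 10.

## Further compounds

F1 | step 4 | 5-bromo-2-[(3,4-dimethoxyphenyl)methoxy]-3-(methoxymethoxy)benzaldehyde | COCOc1cc(Br)cc(C=O)c1OCc1ccc(OC)c(OC)c1
F2 | step 4 | 1-{5-bromo-2-[(3,4-dimethoxyphenyl)methoxy]-3-(methoxymethoxy)phenyl}-2,2,2-trichloroethanol (racemic) | COCOc1cc(Br)cc(C(O)C(Cl)(Cl)Cl)c1OCc1ccc(OC)c(OC)c1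
F3 | step 4 | {5-bromo-2-[(3,4-dimethoxyphenyl)methoxy]-3-(methoxymethoxy)phenyl}acetic acid | COCOc1cc(Br)cc(CC(=O)O)c1OCc1ccc(OC)c(OC)c1
F4 | step 4 | methyl {5-bromo-2-[(3,4-dimethoxyphenyl)methoxy]-3-(methoxymethoxy)phenyl}acetate | COCOc1cc(Br)cc(CC(=O)OC)c1OCc1ccc(OC)c(OC)c1
F5 | step 4 | methyl diazo{5-bromo-2-[(3,4-dimethoxyphenyl)methoxy]-3-(methoxymethoxy)phenyl}acetate | COCOc1cc(Br)cc(C(=[N+]=[N-])C(=O)OC)c1OCc1ccc(OC)c(OC)c1
F6 | step 3 | 5-bromo-3-(methoxymethoxy)-2-(prop-2-en-1-yloxy)benzaldehyde | C=CCOc1c(C=O)cc(Br)cc1OCOC
F7 | step 3 | 5-bromo-1-[(E)-2-(3,4-dimethoxyphenyl)ethenyl]-3-(methoxymethoxy)-2-(prop-2-en-1-yloxy)benzene | C=CCOc1c(/C=C/c2ccc(OC)c(OC)c2)cc(Br)cc1OCOC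
F8 | step 1 | 5-bromo-2,3-bis(methoxymethoxy)benzaldehyde | COCOc1cc(Br)cc(C=O)c1OCOC
F9 | step 5 | (2R,3S)-5-bromo-2-(3,4-dimethoxyphenyl)-7-(methoxymethoxy)-2,3-dihydro-1-benzofuran-3-carbaldehyde (cis) | COc1ccc([C@@H]2Oc3c(OCOC)cc(Br)cc3[C@@H]2C=O)cc1OC
F10 | step 5 | (2R,3R)-5-bromo-2-(3,4-dimethoxyphenyl)-7-(methoxymethoxy)-2,3-dihydro-1-benzofuran-3-carbaldehyde (trans) | COc1ccc([C@@H]2Oc3c(OCOC)cc(Br)cc3[C@H]2C=O)cc1OC
F11 | step 7 | (2R,3S)-2-(3,4-dimethoxyphenyl)-3-(hydroxymethyl)-7-(methoxymethoxy)-2,3-dihydro-1-benzofuran-5-carbaldehyde | COc1ccc([C@@H]2Oc3c(OCOC)cc(C=O)cc3[C@H]2CO)cc1OC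
A1 | alternative 1 | (2R,3S)-3,5-bis{[(tert-butyldimethylsilyl)oxy]methyl}-2-(3,4-dimethoxyphenyl)-2,3-dihydro-1-benzofuran-7-ol | COc1ccc([C@@H]2Oc3c(O)cc(CO[Si](C)(C)C(C)(C)C)cc3[C@H]2CO[Si](C)(C)C(C)(C)C)cc1OC
A2 | alternative 2 | tert-butyl{[(2R,3S)-5-bromo-2-(3,4-dimethoxyphenyl)-7-(methoxymethoxy)-2,3-dihydro-1-benzofuran-3-yl]methoxy}dimethylsilane | COc1ccc([C@@H]2Oc3c(OCOC)cc(Br)cc3[C@H]2CO[Si](C)(C)C(C)(C)C)cc1OC
A3 | alternative 3 | methyl (2R,3R)-5-bromo-2-(3,4-dimethoxyphenyl)-7-(pivaloyloxy)-2,3-dihydro-1-benzofuran-3-carboxylate | COc1ccc([C@@H]2Oc3c(OC(=O)C(C)(C)C)cc(Br)cc3[C@H]2C(=O)OC)cc1OC
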